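**Plan**

1. The retrosynthesis cuts, in this order, C8–C15′ (a 1,3-shift that contracts a seven-membered ring to the bridged cyclopentanone), C11–C15′ (anionic 5-exo closure), C13–C14′ (Claisen rearrangement) and the temporary O12–C12′ ether tether (Mitsunobu), leaving hydroxyquinone 26 and allylic alcohol 17.
2. 26 comes from sugiol by contraction of ring B (aryl 1,2-shift) and oxidation of ring C; 17 comes from abietic acid by cleavage of the C13–C14 bond of ring C, excision of the isopropyl ketone carbons and addition of a Z-configured C4 alkenyl unit.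
3. Forward order: ether tether, then the C13–C14′ bond, then the cyclopentanol bridge C13–C14′–C15′–C11–C12 (bicycle 32), then the ring C15′–C11–C9–C8–C14–C13–C14′ shrinks to the cyclopentanone C14′–C15′–C8–C14–C13.
4. Enabling feature: in 32 the carbinol C11 sits between the C12 ketone and the C9=C8 bond of the C14 enone, so loss of C15′ from C11 leaves a radical anion spread over the whole ene-trione of ring C, and C15′, held on the α-face by C14′, can return only at C8.
5. Stereochemistry: abietic acid supplies C4′, C5′, C9′ and C10′; sugiol supplies C5 and C10; the ring contraction sets C7; the reagent-controlled C12′ carbinol is relayed by the chair Claisen transition state to C13, C14′ and the E-C12′=C13′ bond; C8 follows from the tether.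

Key step: step 22

Remark: the 6-5-6 half keeps abietane numbers (ring B methine C7 carries the formyl carbon C6) and the labdane half carries primed numbers (bridge methine C14′, bridge methylene C15′); abietic acid, sugiol and but-2-yn-1-ol are taken as the purchased starting materials.

**Labdane fragment**

Step 1
Reactants: 1 (−)-abietic acid; 2 2-(trimethylsilyl)ethanol
Product: 3 2-(trimethylsilyl)ethyl abietate
Conditions: PPh3, DIAD, THF, 0 °C → rt
Reagents that add atoms: none
Why: Mitsunobu esterification activates the primary alcohol, so the hindered C18 carboxylate is alkylated without acid that would isomerise the diene, and the resulting ester is cleavable by fluoride at the end.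

Step 2
Reactants: 3 2-(trimethylsilyl)ethyl abietate
Product: 5 seco keto enal (ring C opened between C13 and C14), via cis-diol 4 (not isolated)
Conditions: OsO4 (cat.), NaIO4, 2,6-lutidine, dioxane–H2O, rt
Reagents that add atoms: osmium tetroxide O=[Os](=O)(=O)=O (transfers both oxygens); sodium periodate [Na+].[O-]I(=O)(=O)=O (restores it)
Why: Lemieux–Johnson cleavage, in which OsO4 should dihydroxylate the more exposed C13=C14 bond of the diene and periodate cleave the diol, opening ring C while the four stereocentres of rings A and B stay untouched and the C7=C8 bond survives as an electron-poor enal.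

Step 3
Reactants: 5 seco keto enal
Product: 6 seco keto allylic alcohol
Conditions: NaBH4, MeOH–CH2Cl2, −78 °C
Reagents that add atoms: none
Why: chemoselective 1,2-reduction of the aldehyde by hydride at low temperature, the hindered isopropyl ketone reacting far more slowly.

Step 4
Reactants: 6 seco keto allylic alcohol
Product: 9 labd-8(17)-ene isopropyl ketone, via sulfonylhydrazine adduct 7 (not isolated), via allylic diazene 8 (not isolated)
Conditions: 2-nitrobenzenesulfonylhydrazide, PPh3, DIAD, THF, −30 °C → rt
Reagents that add atoms: none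
Why: reductive 1,3-transposition of an allylic alcohol (Mitsunobu displacement by the sulfonylhydrazide, loss of sulfinate, retro-ene loss of N2 from the monoalkyl diazene), which moves the double bond to the exocyclic C8=CH2 position of a labdane and delivers hydrogen to C7.

Step 5
Reactants: 9 labd-8(17)-ene isopropyl ketone
Product: 11 labdane C12 aldehyde, via alpha-ketol 10 (not isolated)
Conditions: LiN(iPr)2, THF, −78 °C; 2-(phenylsulfonyl)-3-phenyloxaziridine; then Pb(OAc)4, MeOH–PhH, 0 °C on the crude ketol
Reagents that add atoms: 2-(phenylsulfonyl)-3-phenyloxaziridine O=S(=O)(c1ccccc1)N1OC1c1ccccc1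
Why: kinetic deprotonation at the methylene C12 rather than the isopropyl methine, enolate hydroxylation by the N-sulfonyloxaziridine and glycol-type cleavage of the α-ketol by Pb(OAc)4 excise the isopropyl ketone carbons and leave the C12 aldehyde.

Step 6
Reactants: 12 but-2-yn-1-ol
Product: 13 (Z)-3-iodobut-2-en-1-ol
Conditions: NaAlH2(OCH2CH2OMe)2, THF, 0 °C; then I2, −78 °C
Reagents that add atoms: iodine II
Why: hydroxyl-directed trans-hydroalumination of the propargylic alcohol places aluminium on C3 cis to the CH2OH group, and iodinolysis with retention gives the Z-iodoalkene.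

Step 7
Reactants: 13 (Z)-3-iodobut-2-en-1-ol
Product: 14 Z-iodoalkene tert-butyldimethylsilyl ether
Conditions: TBSCl, imidazole, DMF, rt
Reagents that add atoms: tert-butyldimethylsilyl chloride CC(C)(C)[Si](C)(C)Cl
Why: standard silylation of the primary alcohol, which masks the later C15′ oxygen through the coupling, the Mitsunobu step and the Claisen step.

Step 8
Reactants: 11 labdane C12 aldehyde; 14 Z-iodoalkene tert-butyldimethylsilyl ether
Product: 15 labdane allylic alcohol (both C12′ epimers)
Conditions: CrCl2, NiCl2 (cat.), DMF–THF, rt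
Reagents that add atoms: none
Why: Nozaki–Hiyama–Kishi coupling, in which the alkenylchromium species adds only to the aldehyde with retention of the Z geometry; the new carbinol centre is formed without control and is corrected in steps 9 and 10.

Step 9
Reactants: 15 labdane allylic alcohol (both C12′ epimers)
Product: 16 labdane Z-enone
Conditions: Dess–Martin periodinane, NaHCO3, CH2Cl2, 0 °C
Reagents that add atoms: none
Why: Dess–Martin oxidation of the secondary allylic alcohol under buffered conditions that leave the silyl ether and both alkenes alone.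

Step 10
Reactants: 16 labdane Z-enone
Product: 17 (12′R,13′Z)-allylic alcohol
Conditions: (S)-2-methyl-CBS-oxazaborolidine (cat.), BH3·SMe2, THF, −30 °C
Reagents that add atoms: none
Why: Corey–Bakshi–Shibata reduction, in which the α-methylalkenyl group acts as the large substituent, so the (S)-catalyst should deliver hydride to give the (12′R)-alcohol.

**Quinone fragment**

Step 11
Reactants: 18 (+)-sugiol
Product: 19 sugiol triisopropylsilyl ether
Conditions: iPr3SiCl, imidazole, DMF, rt
Reagents that add atoms: triisopropylsilyl chloride CC(C)[Si](Cl)(C(C)C)C(C)C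
Why: silylation of the phenol, which protects it from the trivalent iodine oxidant of step 13 and keeps the para-oxygen donor that assists the benzylic chemistry.

Step 12
Reactants: 19 sugiol triisopropylsilyl ether
Product: 21 6,7-dehydroferruginol triisopropylsilyl ether, via benzylic alcohol 20 (not isolated)
Conditions: NaBH4, MeOH–THF, 0 °C; then TsOH·H2O (cat.), PhH, 60 °C
Reagents that add atoms: none
Why: hydride reduction of the aryl ketone followed by acid-catalysed E1 dehydration of the para-silyloxybenzylic alcohol gives the styrene-type C6=C7 alkene.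

Step 13
Reactants: 21 6,7-dehydroferruginol triisopropylsilyl ether
Product: 22 ring-contracted aryl dimethyl acetal (6-5-6 tricycle)
Conditions: PhI(OH)OTs, MeOH, 0 °C → rt
Reagents that add atoms: methanol CO
Why: oxidative ring contraction of a 1,2-dihydronaphthalene by a trivalent iodine reagent, in which iodine adds to the non-benzylic alkene carbon from the α-face, methanol adds to the benzylic carbon, and 1,2-shift of the aryl carbon C8 with loss of iodobenzene makes ring B five-membered and turns the benzylic carbon into the acetal of the formyl group, placed α on C7 (cis to H5) by the anti course of the shift.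

Step 14
Reactants: 22 ring-contracted aryl dimethyl acetal
Product: 23 ring-contracted phenol
Conditions: Bu4NF, THF, 0 °C
Reagents that add atoms: none
Why: fluoride cleavage of the aryl silyl ether under conditions that leave the dimethyl acetal intact.

Step 15
Reactants: 23 ring-contracted phenol
Product: 24 11,12-ortho-quinone
Conditions: 2-iodoxybenzoic acid, DMF, rt
Reagents that add atoms: 2-iodoxybenzoic acid O=C1OI(=O)(O)c2ccccc12
Why: regioselective ortho-oxidation of a phenol by the pentavalent iodine reagent, which transfers oxygen to the only free ortho carbon (C11) and collapses to the ortho-quinone.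

Step 16
Reactants: 24 11,12-ortho-quinone
Product: 26 hydroxy-para-quinone (taiwaniaquinone A dimethyl acetal), via 14-methoxy ortho-quinone 25 (not isolated)
Conditions: NaOMe (cat.), MeOH, air, rt; then NaOH (aq), rt; then HCl (aq) to pH 4
Reagents that add atoms: sodium hydroxide [Na+].[OH-]
Why: conjugate addition of methoxide to the unsubstituted C14 position of the ortho-quinone and autoxidation give the 14-methoxy ortho-quinone, and addition–elimination hydrolysis of this vinylogous ester gives the 12-hydroxy-11,14-quinone tautomer.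

**Union and endgame**

Step 17
Reactants: 26 hydroxy-para-quinone; 17 (12′R,13′Z)-allylic alcohol
Product: 27 quinone allyl ether (O12–C12′ with 12′S)
Conditions: PPh3, DIAD (premixed), PhMe, 0 °C → rt
Reagents that add atoms: none
Why: Mitsunobu etherification of the acidic vinylogous acid O12–H by the secondary allylic alcohol with inversion at C12′; the O12–C12′ bond is a temporary tether that is absent from the target.

Step 18
Reactants: 27 quinone allyl ether
Product: 28 ene-trione with the C13–C14′ bond
Conditions: PhMe, 90 °C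
Reagents that add atoms: none
Why: Claisen rearrangement of the allyl vinyl ether O12–C12′–C13′=C14′ / C12=C13 through a chair transition state with the C11′ chain equatorial, which cuts the tether, forms the C13–C14′ bond on the α-face of ring C and translates the (12′S) centre and the Z-alkene into the C13 quaternary centre, the C14′ centre and the E-C12′=C13′ bond.

Step 19
Reactants: 28 ene-trione with the C13–C14′ bond
Product: 29 primary alcohol at C15′
Conditions: HF·pyridine, pyridine, THF, 0 °C
Reagents that add atoms: none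
Why: buffered fluoride desilylation of the primary tert-butyldimethylsilyl ether, mild enough for the acetal and the 2-(trimethylsilyl)ethyl ester.

Step 20
Reactants: 29 primary alcohol at C15′
Product: 30 primary iodide at C15′
Conditions: PPh3, I2, imidazole (premixed), CH2Cl2, 0 °C
Reagents that add atoms: iodine II
Why: Appel-type iodination of the unhindered primary alcohol by the preformed iodophosphonium salt, so that no free phosphine meets the ene-trione.

Step 21
Reactants: 30 primary iodide at C15′
Product: 32 C11 carbinol bicycle, via primary alkyllithium 31 (not isolated)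
Conditions: t-BuLi, THF–Et2O–pentane, −100 °C; AcOH quench at −100 °C
Reagents that add atoms: none
Why: halogen–lithium exchange-initiated anionic cyclisation, in which iodine–lithium exchange outruns carbonyl addition of tert-butyllithium and the primary alkyllithium should add 5-exo to the nearest and most electrophilic carbonyl, C11 of the vicinal diketone, from the α-face fixed by C14′.

Step 22
Reactants: 32 C11 carbinol bicycle
Product: 33 protected target (diosphenol with C7 acetal and silylethyl ester)
Conditions: KH, 18-crown-6, THF, 0 °C → rt; NH4Cl (aq)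
Reagents that add atoms: none
Why: Proposed new method: the potassium alkoxide at C11 weakens the adjacent C11–C15′ bond, which should break homolytically to a primary C15′ radical held next to the persistent radical anion of the ring C ene-trione and recombine at C8, a net suprafacial 1,3-shift of C15′ from C11 to C8 by which the seven-membered ring C15′–C11–C9–C8–C14–C13–C14′ of 32 contracts by two atoms to the cyclopentanone C14′–C15′–C8–C14–C13. The closest known reaction types are the oxyanion-accelerated 1,3-shift of 1-vinylcycloalkanolates (two-carbon ring transposition) and the 1,2- to 1,4-adduct isomerisation of quinol alkoxides. The five-membered ring closes in a 5-exo mode onto C8 of the C8=C9 bond, and formation of the conjugated C9=C11 enolate next to the C12 ketone makes the step irreversible. The new quaternary centre C8 is set by the tether, since C15′ hangs from C14′ on the α-face of C13 and can reach C8 only from that face, anti to the C20 methyl group; the C11 centre is lost. The step needs migration of C15′ to C8 in preference to the α-ketol shifts of C9 or C15′ to C12, which are reversible and end in unstabilised alkoxides, whereas the 1,3-shift ends in the delocalised enolate.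

Step 23
Reactants: 33 protected target
Product: 35 target CNP0256710.1, via acetal acid 34 (not isolated)
Conditions: (Me2N)3S+ Me3SiF2−, DMF, 0 °C; then HCl (1 M), THF–H2O, 0 °C
Reagents that add atoms: water O
Why: fluoride-induced fragmentation of the 2-(trimethylsilyl)ethyl ester to the carboxylate, then mild aqueous acid hydrolysis of the dimethyl acetal, with C7 keeping the α-formyl group installed in step 13.

**Compound list**

1 | (−)-abietic acid (abieta-7,13-dien-18-oic acid; 4α-CO2H, 5α-H, 9α-H, 10β-CH3) | CC(C)C1=CC2=CC[C@@H]3[C@](C)(CCC[C@@]3(C)C(=O)O)[C@H]2CC1 | starting material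
2 | 2-(trimethylsilyl)ethanol | C[Si](C)(C)CCO | starting material
3 | 2-(trimethylsilyl)ethyl abietate | CC(C)C1=CC2=CC[C@@H]3[C@](C)(CCC[C@@]3(C)C(=O)OCC[Si](C)(C)C)[C@H]2CC1 | intermediate
4 | 13,14-cis-diol of 3 (C13 and C14 configuration not assigned; cleaved in the same flask) | CC(C)C1(O)C(O)C2=CC[C@@H]3[C@](C)(CCC[C@@]3(C)C(=O)OCC[Si](C)(C)C)[C@H]2CC1 | intermediate (not isolated)
5 | seco keto enal: ring C opened between C13 and C14, C14 aldehyde on C8 conjugated with C7=C8, isopropyl ketone C13 at the end of the C9 side chain, silylethyl ester at C18 | O=CC1=CC[C@@H]2[C@](C)(CCC[C@@]2(C)C(=O)OCC[Si](C)(C)C)[C@H]1CCC(=O)C(C)C | intermediate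
6 | seco keto allylic alcohol (C14 hydroxymethyl on C8 of the C7=C8 bond) | OCC1=CC[C@@H]2[C@](C)(CCC[C@@]2(C)C(=O)OCC[Si](C)(C)C)[C@H]1CCC(=O)C(C)C | intermediate
7 | N-allyl-N-(2-nitrophenylsulfonyl)hydrazine adduct of 6 (nitrogen on C14) | NN(CC1=CC[C@@H]2[C@](C)(CCC[C@@]2(C)C(=O)OCC[Si](C)(C)C)[C@H]1CCC(=O)C(C)C)S(=O)(=O)c1ccccc1[N+](=O)[O-] | intermediate (not isolated)
8 | allylic monoalkyl diazene of 6 (C14–N=NH) | N=NCC1=CC[C@@H]2[C@](C)(CCC[C@@]2(C)C(=O)OCC[Si](C)(C)C)[C@H]1CCC(=O)C(C)C | intermediate (not isolated)
9 | labd-8(17)-ene isopropyl ketone: exocyclic C8=CH2, side chain C9–CH2–CH2–C(=O)–CH(CH3)2, silylethyl ester at C18 | C=C1CC[C@@H]2[C@](C)(CCC[C@@]2(C)C(=O)OCC[Si](C)(C)C)[C@H]1CCC(=O)C(C)C | intermediate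
10 | 12-hydroxy derivative of ketone 9 (α-ketol, both C12 epimers) | C=C1CC[C@@H]2[C@](C)(CCC[C@@]2(C)C(=O)OCC[Si](C)(C)C)[C@H]1CC(O)C(=O)C(C)C | intermediate (not isolated)
11 | labdane C12 aldehyde: 2-(trimethylsilyl)ethyl (4R,5R,9S,10R)-12-oxo-13,14,15,16-tetranorlabd-8(17)-en-18-oate | C=C1CC[C@@H]2[C@](C)(CCC[C@@]2(C)C(=O)OCC[Si](C)(C)C)[C@H]1CC=O | intermediate
12 | but-2-yn-1-ol | CC#CCO | starting material
13 | (Z)-3-iodobut-2-en-1-ol | C/C(I)=C/CO | intermediate
14 | tert-butyl[(Z)-3-iodobut-2-enyloxy]dimethylsilane | C/C(I)=C/CO[Si](C)(C)C(C)(C)C | intermediate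
15 | 2-(trimethylsilyl)ethyl (13Z)-15-(tert-butyldimethylsilyloxy)-12-hydroxylabda-8(17),13-dien-18-oate, both C12′ epimers | C=C1CC[C@@H]2[C@](C)(CCC[C@@]2(C)C(=O)OCC[Si](C)(C)C)[C@H]1CC(O)/C(C)=C\CO[Si](C)(C)C(C)(C)C | intermediate
16 | 2-(trimethylsilyl)ethyl (13Z)-15-(tert-butyldimethylsilyloxy)-12-oxolabda-8(17),13-dien-18-oate | C=C1CC[C@@H]2[C@](C)(CCC[C@@]2(C)C(=O)OCC[Si](C)(C)C)[C@H]1CC(=O)/C(C)=C\CO[Si](C)(C)C(C)(C)C | intermediate
17 | 2-(trimethylsilyl)ethyl (12R,13Z)-15-(tert-butyldimethylsilyloxy)-12-hydroxylabda-8(17),13-dien-18-oate | C=C1CC[C@@H]2[C@](C)(CCC[C@@]2(C)C(=O)OCC[Si](C)(C)C)[C@H]1C[C@@H](O)/C(C)=C\CO[Si](C)(C)C(C)(C)C | intermediate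
18 | (+)-sugiol (12-hydroxyabieta-8,11,13-trien-7-one; 5α-H, 10β-CH3) | CC(C)c1cc2C(=O)C[C@H]3C(C)(C)CCC[C@]3(C)c2cc1O | starting material
19 | sugiol triisopropylsilyl ether | CC(C)c1cc2C(=O)C[C@H]3C(C)(C)CCC[C@]3(C)c2cc1O[Si](C(C)C)(C(C)C)C(C)C | intermediate
20 | 7-hydroxy compound from 19 (benzylic alcohol, C7 epimers) | CC(C)c1cc2C(O)C[C@H]3C(C)(C)CCC[C@]3(C)c2cc1O[Si](C(C)C)(C(C)C)C(C)C | intermediate (not isolated)
21 | 6,7-dehydroferruginol triisopropylsilyl ether (abieta-6,8,11,13-tetraene) | CC(C)c1cc2C=C[C@H]3C(C)(C)CCC[C@]3(C)c2cc1O[Si](C(C)C)(C(C)C)C(C)C | intermediate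
22 | ring-contracted aryl acetal: 6-5-6 tricycle, ring B = C5, C7, C8, C9, C10; C7 carries H (β) and CH(OCH3)2 (α, cis to H5); 12-triisopropylsilyloxy, 13-isopropyl | COC(OC)[C@H]1c2cc(C(C)C)c(O[Si](C(C)C)(C(C)C)C(C)C)cc2[C@@]2(C)CCCC(C)(C)[C@H]12 | intermediate
23 | phenol from 22 (12-OH) | COC(OC)[C@H]1c2cc(C(C)C)c(O)cc2[C@@]2(C)CCCC(C)(C)[C@H]12 | intermediate
24 | 11,12-ortho-quinone (C8=C9 and C13=C14 double bonds, H on C14) | COC(OC)[C@H]1C2=C([C@@]3(C)CCCC(C)(C)[C@H]13)C(=O)C(=O)C(C(C)C)=C2 | intermediate
25 | 14-methoxy-11,12-ortho-quinone | COC(OC)[C@H]1C2=C([C@@]3(C)CCCC(C)(C)[C@H]13)C(=O)C(=O)C(C(C)C)=C2OC | intermediate (not isolated)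
26 | taiwaniaquinone A dimethyl acetal: 12-hydroxy-13-isopropyl-11,14-para-quinone with 7α-CH(OCH3)2 | COC(OC)[C@H]1C2=C([C@@]3(C)CCCC(C)(C)[C@H]13)C(=O)C(O)=C(C(C)C)C2=O | intermediate
27 | quinone allyl ether: O12 of 26 bonded to C12′ (S) of the (13′Z)-labdane unit | C=C1CC[C@@H]2[C@](C)(CCC[C@@]2(C)C(=O)OCC[Si](C)(C)C)[C@H]1C[C@H](OC1=C(C(C)C)C(=O)C2=C(C1=O)[C@@]3(C)CCCC(C)(C)[C@@H]3[C@H]2C(OC)OC)/C(C)=C\CO[Si](C)(C)C(C)(C)C | intermediate
28 | ene-trione: ring C is a cyclohex-8-ene-11,12,14-trione; quaternary C13 (R) carries isopropyl and C14′ (S); C14′ carries H, CH2OSi(tBu)Me2 (C15′) and the (E)-C13′(CH3)=C12′H–C11′H2–labdane chain | C=C1CC[C@@H]2[C@](C)(CCC[C@@]2(C)C(=O)OCC[Si](C)(C)C)[C@H]1C/C=C(\C)[C@H](CO[Si](C)(C)C(C)(C)C)[C@@]1(C(C)C)C(=O)C(=O)C2=C(C1=O)[C@H](C(OC)OC)[C@H]3C(C)(C)CCC[C@]23C | intermediate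
29 | primary alcohol (C15′–OH) of the ene-trione | C=C1CC[C@@H]2[C@](C)(CCC[C@@]2(C)C(=O)OCC[Si](C)(C)C)[C@H]1C/C=C(\C)[C@H](CO)[C@@]1(C(C)C)C(=O)C(=O)C2=C(C1=O)[C@H](C(OC)OC)[C@H]3C(C)(C)CCC[C@]23C | intermediate
30 | primary iodide (C15′–I) of the ene-trione | C=C1CC[C@@H]2[C@](C)(CCC[C@@]2(C)C(=O)OCC[Si](C)(C)C)[C@H]1C/C=C(\C)[C@H](CI)[C@@]1(C(C)C)C(=O)C(=O)C2=C(C1=O)[C@H](C(OC)OC)[C@H]3C(C)(C)CCC[C@]23C | intermediate
31 | primary alkyllithium (C15′–Li) | C=C1CC[C@@H]2[C@](C)(CCC[C@@]2(C)C(=O)OCC[Si](C)(C)C)[C@H]1C/C=C(\C)[C@H](C[Li])[C@@]1(C(C)C)C(=O)C(=O)C2=C(C1=O)[C@H](C(OC)OC)[C@H]3C(C)(C)CCC[C@]23C | intermediate (not isolated)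
32 | C11 carbinol bicycle: C15′ bonded to C11 (R, tertiary OH); bicyclo[3.2.1]octene with the C12 ketone as one-carbon bridge between C11 and C13; enone C9=C8–C14=O | C=C1CC[C@@H]2[C@](C)(CCC[C@@]2(C)C(=O)OCC[Si](C)(C)C)[C@H]1C/C=C(\C)[C@@H]1C[C@]2(O)C(=O)[C@@]1(C(C)C)C(=O)C3=C2[C@@]2(C)CCCC(C)(C)[C@@H]2[C@H]3C(OC)OC | intermediate
33 | protected target: C15′ bonded to C8 (S); C14 ketone bridges C8 and C13; diosphenol C9=C11(OH)–C12=O; C7 dimethyl acetal; 2-(trimethylsilyl)ethyl ester | C=C1CC[C@@H]2[C@](C)(CCC[C@@]2(C)C(=O)OCC[Si](C)(C)C)[C@H]1C/C=C(\C)[C@@H]1C[C@@]23C(=O)[C@]1(C(C)C)C(=O)C(O)=C2[C@@]1(C)CCCC(C)(C)[C@@H]1[C@H]3C(OC)OC | intermediate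
34 | carboxylic acid with the C7 dimethyl acetal | C=C1CC[C@@H]2[C@](C)(CCC[C@@]2(C)C(=O)O)[C@H]1C/C=C(\C)[C@@H]1C[C@@]23C(=O)[C@]1(C(C)C)C(=O)C(O)=C2[C@@]1(C)CCCC(C)(C)[C@@H]1[C@H]3C(OC)OC | intermediate (not isolated)
35 | CNP0256710.1 | C=C1CC[C@@H]2[C@](C)(CCC[C@@]2(C)C(=O)O)[C@H]1C/C=C(\C)[C@@H]1C[C@@]23C(=O)[C@]1(C(C)C)C(=O)C(O)=C2[C@@]1(C)CCCC(C)(C)[C@@H]1[C@H]3C=O | target

**Step count**

Total steps: 23. Longest linear sequence: 15 (steps 1–5, 8–10 and 17–23).

**Steps most likely to fail**

Step 22 (key step). The alkoxide may not shed C15′ at a useful rate, or may drain by α-ketol shifts and by retro-Claisen opening of the 1,3-diketone before the 1,3-shift occurs. Fallback with known chemistry: set out from iodide 30 and close the C8–C15′ bond directly by tin hydride radical cyclisation (Bu3SnH, azobisisobutyronitrile, PhH, 80 °C). The primary C15′ radical should add 5-exo to C8 of the C8=C9–C11=O enone from the α-face, the C9 radical takes up hydrogen, and the resulting α-diketone enolises to 33, where the route is rejoined. No new compound arises (F0).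

Step 21. Electron transfer from the alkyllithium or from tert-butyllithium to the easily reduced ene-trione, or addition to the C12 or C14 carbonyl, may compete with the 5-exo addition to C11. Fallback: set out from iodide 30 and reverse the polarity with SmI2 (THF, −78 °C). The ene-trione is reduced to the ring C enediolate, which should displace the primary iodide through carbon; alkylation through C11 returns to the route at 32, and any material alkylated through C8 is already 33. No new compound arises (F0).

Step 17. Etherification may occur at O14 instead of O12, giving the ortho-quinone ether that would rearrange on the wrong face, or by allylic transposition (attack at C14′). Fallback: set out from 26 and from enone 16. Methylation of 26 (MeI, Ag2O) gives the 12-methyl ether F1. Reduction of 16 with the (R)-configured oxazaborolidine gives the (12′S)-alcohol F2. The potassium alkoxide of F2 (KH, THF, 0 °C) should then exchange with the methoxy group of F1 by conjugate addition–elimination at C12, with retention at C12′, and the route is rejoined at 27.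

**Further compounds**

F0 | step 22 | none | none
F0 | step 21 | none | none
F1 | step 17 | 12-O-methyl ether of hydroxyquinone 26 | COC(OC)[C@H]1C2=C([C@@]3(C)CCCC(C)(C)[C@H]13)C(=O)C(OC)=C(C(C)C)C2=O
F2 | step 17 | 2-(trimethylsilyl)ethyl (12S,13Z)-15-(tert-butyldimethylsilyloxy)-12-hydroxylabda-8(17),13-dien-18-oate | C=C1CC[C@@H]2[C@](C)(CCC[C@@]2(C)C(=O)OCC[Si](C)(C)C)[C@H]1C[C@H](O)/C(C)=C\CO[Si](C)(C)C(C)(C)C
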